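Units: unit 1 is the isoflavone arylated at C3' of its ring B; unit 2 is the isoflavone bonded through C8 of its ring A. Retrosynthetic cuts, in order: the four O–alkyl bonds of a tetraether; O1–C2, C2–C3 and C4–C4a of the pyranone of unit 2; C8–C8a, C6–C7 and C4a–C8a of ring A of unit 2; C3'–C8 as an aryl–alkyne bond; last, the pyranone of unit 1.
Enabling feature: in ring A of unit 2 the aryl-bearing C8 lies between the two oxygen-bearing carbons C7 and C8a. This O–C(Ar)–O triad maps onto an ynol ether oxygen (on C7), the ynol ether beta carbon (C8) and a ketene carbonyl (C8a). Cyclobutenone therefore supplies C8a, C6, C5 and C4a, and an aryl ethoxyalkyne supplies C8 and C7.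
Forward order: pyranone of unit 1 (resorcinol, iodoarylacetic acid, one-carbon unit), O-methylation, Stille alkynylation at C3' (the future axis bond, made as an unhindered sp2–sp bond), benzannulation (ring A of unit 2 grows around that bond), ortho acylation, pyranone of unit 2, global dealkylation.
Stereochemistry: the C3'–C8 axis is the only stereogenic element. It forms as the racemate, and the (M) form is taken from the final tetraphenol by chromatography on a chiral phase, so no later step can erode it.

Key step: step 6

Assumption: the axis with three ortho substituents is taken to be configurationally stable at room temperature, as the occurrence of a single atropisomer implies; a SMILES string does not carry the axial descriptor, so rac, (M) and (P) are given in the names.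

Step 1
Reactants: 1 resorcinol; 2 2-(3-iodo-4-methoxyphenyl)acetic acid
Product: 5 7-hydroxy-3-(3-iodo-4-methoxyphenyl)chromen-4-one, via deoxybenzoin 3 (not isolated), via enaminone 4 (not isolated)
Conditions: BF3·OEt2 (as solvent), 85 °C; cool, DMF, then MsCl in DMF, 50 → 80 °C; poured into ice water
Reagents that add atoms: N,N-dimethylformamide, CN(C)C=O
Why: Nencki-type Friedel–Crafts acylation of resorcinol at C4 (its two ortho/para-activated positions are equivalent) gives 3, Vilsmeier-type aminomethylenation of the activated methylene gives 4, and addition–elimination by the ortho phenol closes the pyranone in the established one-pot isoflavone synthesis, which leaves the aryl iodide and the methyl ether intact.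

Step 2
Reactants: 5 7-hydroxy-3-(3-iodo-4-methoxyphenyl)chromen-4-one
Product: 6 3-(3-iodo-4-methoxyphenyl)-7-methoxychromen-4-one
Conditions: MeI, K2CO3, acetone, reflux
Reagents that add atoms: iodomethane, CI
Why: Williamson etherification of the only free phenol masks it ahead of the organometallic and ketene steps, and K2CO3 in acetone affects neither the chromone nor the aryl iodide.

Step 3
Reactants: 6 3-(3-iodo-4-methoxyphenyl)-7-methoxychromen-4-one; 7 tributyl(ethoxyethynyl)stannane
Product: 8 3-[3-(ethoxyethynyl)-4-methoxyphenyl]-7-methoxychromen-4-one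
Conditions: Pd(PPh3)4 (5 mol %), DMF, 50 °C, argon; chromatography on Et3N-deactivated silica
Reagents that add atoms: none
Why: Stille coupling of an aryl iodide with an alkynylstannane (the fastest-transferring tin ligand) runs under neutral conditions well below the retro-ene range of an ethyl ynol ether, and base-washed silica protects the acid-labile product from hydration.

Step 4
Reactants: 9 3-oxocyclobutane-1-carboxylic acid
Product: 10 3-bromocyclobutan-1-one
Conditions: HgO, Br2, MgSO4 (desiccant), CH2Cl2, reflux
Reagents that add atoms: bromine, BrBr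
Why: The Cristol–Firth variant of the Hunsdiecker reaction replaces the carboxyl group by bromine through radical bromodecarboxylation and is the established entry to this bromoketone.

Step 5
Reactants: 10 3-bromocyclobutan-1-one
Product: 11 cyclobut-2-en-1-one
Conditions: n-Bu3N, neat, rt, reduced pressure, product condensed at −78 °C; kept cold as a toluene solution and used promptly
Reagents that add atoms: none
Why: Dehydrobromination beta to the ketone (E1cB type) with a high-boiling, non-nucleophilic amine lets the volatile enone distil out as it forms, which limits its polymerisation.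

Step 6
Reactants: 8 3-[3-(ethoxyethynyl)-4-methoxyphenyl]-7-methoxychromen-4-one; 11 cyclobut-2-en-1-one
Product: 16 3-[3-(2-ethoxy-6-hydroxyphenyl)-4-methoxyphenyl]-7-methoxychromen-4-one, via vinylketene 12 (not isolated), via 4-vinylcyclobutenone 13 (not isolated), via dienylketene 14 (not isolated), via cyclohexadienone 15 (not isolated)
Conditions: 11 (3 equiv, added in portions as a toluene solution), toluene, BHT (trace), sealed vessel, 80 °C until 8 is consumed, then 110 °C; cat. K2CO3, MeOH, rt, to reverse any O-acylation of the phenol by excess ketene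
Reagents that add atoms: none
Why: Heating opens 11 by a four-electron conrotatory electrocyclic reaction to vinylketene 12, which adds [2+2] to the ynol ether: the aryl-bearing alkyne carbon, made nucleophilic by the ethoxy oxygen, attacks the ketene carbonyl carbon (C8–C8a) and the oxygen-bearing carbon bonds to the ketene alpha carbon (C7–C6), giving 13. Reversible four-electron opening of 13 breaks the C8a–C6 link and gives dienylketene 14 with ketene and vinyl group cis; a six-electron disrotatory electrocyclisation (C4a–C8a) then closes ring A of unit 2, and dienone 15 tautomerises to phenol 16. This is the Danheiser benzannulation of a cyclobutenone with an alkoxyalkyne. The one selectivity required is the orientation of the ketene–alkyne cycloaddition; the O–C≡C–Ar polarisation fixes it so that the aryl group ends up between OH and OEt, and the electron-poor, trisubstituted chromone C2=C3 bond should not compete as a ketenophile. No stereocentre is formed, and the new axis with three ortho substituents arises as the racemate. The first temperature stage keeps 8 below the range where ethyl ynol ethers lose ethene, the hotter stage acts only on the stable enol ether 13, and portionwise excess of 11 offsets its polymerisation.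

Step 7
Reactants: 16 3-[3-(2-ethoxy-6-hydroxyphenyl)-4-methoxyphenyl]-7-methoxychromen-4-one; 17 2-(4-methoxyphenyl)acetic acid
Product: 18 3-[3-[6-ethoxy-2-hydroxy-3-[2-(4-methoxyphenyl)acetyl]phenyl]-4-methoxyphenyl]-7-methoxychromen-4-one
Conditions: BF3·OEt2 (as solvent), 80 °C; ice water
Reagents that add atoms: none
Why: Friedel–Crafts acylation under Nencki/Fries-type conditions should go to the carbon ortho to OH and para to OEt (future C4a), as with simple 3-alkoxyphenols, because the ketone formed there is held as a six-membered boron chelate, while the anisole-type ring B and the carbonyl-deactivated ring A of unit 1 are far less nucleophilic than the resorcinol-type ring.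

Step 8
Reactants: 18 3-[3-[6-ethoxy-2-hydroxy-3-[2-(4-methoxyphenyl)acetyl]phenyl]-4-methoxyphenyl]-7-methoxychromen-4-one
Product: 20 7-ethoxy-8-[2-methoxy-5-(7-methoxy-4-oxochromen-3-yl)phenyl]-3-(4-methoxyphenyl)chromen-4-one, via enaminone 19 (not isolated)
Conditions: Me2NCH(OMe)2, toluene, 100 °C
Reagents that add atoms: N,N-dimethylformamide dimethyl acetal, COC(OC)N(C)C
Why: Condensation of the doubly activated methylene with the amide acetal gives 19, and addition–elimination of the ortho phenol at the enamine carbon (six-membered closure, loss of dimethylamine) forms the pyranone of unit 2, which is the standard amide-acetal isoflavone synthesis from 2-hydroxydeoxybenzoins.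

Step 9
Reactants: 20 7-ethoxy-8-[2-methoxy-5-(7-methoxy-4-oxochromen-3-yl)phenyl]-3-(4-methoxyphenyl)chromen-4-one
Product: 21 rac-bisoflavolin C, 7-hydroxy-8-[2-hydroxy-5-(7-hydroxy-4-oxochromen-3-yl)phenyl]-3-(4-hydroxyphenyl)chromen-4-one
Conditions: BBr3 (excess), CH2Cl2, −78 °C → rt; then H2O, 0 °C
Reagents that add atoms: none
Why: Lewis acid ether cleavage with BBr3 removes aryl methyl and aryl ethyl ethers alike by bromide attack at the O-alkyl carbon, and the vinylogous ester units of both chromones are inert, as is known for the demethylation of methoxyisoflavones.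

Step 10
Reactants: 21 rac-bisoflavolin C
Product: 22 (M)-bisoflavolin C
Conditions: preparative HPLC, amylose tris(3,5-dimethylphenylcarbamate) on silica, hexane/EtOH/0.1% TFA, ≤ 20 °C
Reagents that add atoms: none
Why: Resolution by chromatography on a polysaccharide chiral stationary phase should separate the two atropisomers at or below room temperature, the (M) enantiomer is identified by comparing its ECD curve with a calculated one and with the chiroptical data of the natural product, and the (P) enantiomer can be re-equilibrated by heating and resubmitted.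

Compound list
1 | resorcinol | Oc1cccc(O)c1 | starting material
2 | 2-(3-iodo-4-methoxyphenyl)acetic acid | COc1ccc(CC(=O)O)cc1I | starting material
3 | 1-(2,4-dihydroxyphenyl)-2-(3-iodo-4-methoxyphenyl)ethan-1-one | COc1ccc(CC(=O)c2ccc(O)cc2O)cc1I | intermediate
4 | 1-(2,4-dihydroxyphenyl)-3-(dimethylamino)-2-(3-iodo-4-methoxyphenyl)prop-2-en-1-one (alkene geometry not fixed) | COc1ccc(C(=CN(C)C)C(=O)c2ccc(O)cc2O)cc1I | intermediate
5 | 7-hydroxy-3-(3-iodo-4-methoxyphenyl)chromen-4-one | COc1ccc(-c2coc3cc(O)ccc3c2=O)cc1I | intermediate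
6 | 3-(3-iodo-4-methoxyphenyl)-7-methoxychromen-4-one | COc1ccc(-c2coc3cc(OC)ccc3c2=O)cc1I | intermediate
7 | tributyl(ethoxyethynyl)stannane | CCCC[Sn](CCCC)(CCCC)C#COCC | starting material
8 | 3-[3-(ethoxyethynyl)-4-methoxyphenyl]-7-methoxychromen-4-one | CCOC#Cc1cc(-c2coc3cc(OC)ccc3c2=O)ccc1OC | intermediate
9 | 3-oxocyclobutane-1-carboxylic acid | O=C1CC(C(=O)O)C1 | starting material
10 | 3-bromocyclobutan-1-one | O=C1CC(Br)C1 | intermediate
11 | cyclobut-2-en-1-one | O=C1CC=C1 | intermediate
12 | buta-1,3-dien-1-one (vinylketene) | C=CC=C=O | intermediate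
13 | 3-[3-(2-ethoxy-3-ethenyl-4-oxocyclobut-1-en-1-yl)-4-methoxyphenyl]-7-methoxychromen-4-one (racemic) | C=CC1C(=O)C(c2cc(-c3coc4cc(OC)ccc4c3=O)ccc2OC)=C1OCC | intermediate
14 | (3E)-3-ethoxy-2-[2-methoxy-5-(7-methoxy-4-oxochromen-3-yl)phenyl]hexa-1,3,5-trien-1-one (ketene carbon and vinyl group cis) | C=C\C=C(OCC)/C(=C=O)c1cc(-c2coc3cc(OC)ccc3c2=O)ccc1OC | intermediate
15 | 3-ethoxy-2-[2-methoxy-5-(7-methoxy-4-oxochromen-3-yl)phenyl]cyclohexa-2,4-dien-1-one | CCOC1=C(c2cc(-c3coc4cc(OC)ccc4c3=O)ccc2OC)C(=O)CC=C1 | intermediate
16 | 3-[3-(2-ethoxy-6-hydroxyphenyl)-4-methoxyphenyl]-7-methoxychromen-4-one (racemic axis) | CCOc1cccc(O)c1-c1cc(-c2coc3cc(OC)ccc3c2=O)ccc1OC | intermediate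
17 | 2-(4-methoxyphenyl)acetic acid | COc1ccc(CC(=O)O)cc1 | starting material
18 | 3-[3-[6-ethoxy-2-hydroxy-3-[2-(4-methoxyphenyl)acetyl]phenyl]-4-methoxyphenyl]-7-methoxychromen-4-one (racemic axis) | CCOc1ccc(C(=O)Cc2ccc(OC)cc2)c(O)c1-c1cc(-c2coc3cc(OC)ccc3c2=O)ccc1OC | intermediate
19 | 3-[3-[3-[3-(dimethylamino)-2-(4-methoxyphenyl)prop-2-enoyl]-6-ethoxy-2-hydroxyphenyl]-4-methoxyphenyl]-7-methoxychromen-4-one (alkene geometry not fixed) | CCOc1ccc(C(=O)C(=CN(C)C)c2ccc(OC)cc2)c(O)c1-c1cc(-c2coc3cc(OC)ccc3c2=O)ccc1OC | intermediate
20 | 7-ethoxy-8-[2-methoxy-5-(7-methoxy-4-oxochromen-3-yl)phenyl]-3-(4-methoxyphenyl)chromen-4-one (racemic axis) | CCOc1ccc2c(=O)c(-c3ccc(OC)cc3)coc2c1-c1cc(-c2coc3cc(OC)ccc3c2=O)ccc1OC | intermediate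
21 | rac-bisoflavolin C | O=c1c(-c2ccc(O)c(-c3c(O)ccc4c(=O)c(-c5ccc(O)cc5)coc34)c2)coc2cc(O)ccc12 | intermediate
22 | (M)-bisoflavolin C | O=c1c(-c2ccc(O)c(-c3c(O)ccc4c(=O)c(-c5ccc(O)cc5)coc34)c2)coc2cc(O)ccc12 | target

Total step count: 10. Longest linear sequence: 8 steps (1, 2, 3, 6, 7, 8, 9, 10); steps 4 and 5 form the side branch to cyclobutenone.

Steps most likely to fail

Step 6. The unsubstituted cyclobutenone has little direct precedent as a partner for an aryl-substituted ynol ether. Four processes could hurt the step:
- polymerisation of the enone faster than its ring opening;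
- thermal loss of ethene from the ynol ether;
- direct addition of the ynol ether to the strained enone;
- arrest of the cascade at the four-membered ring stage.

The fallback makes the axis by cross-coupling. It sets out from iodide 6. Miyaura borylation (B2pin2, PdCl2(dppf), KOAc, dioxane, 80 °C) would give 7-methoxy-3-[4-methoxy-3-(4,4,5,5-tetramethyl-1,3,2-dioxaborolan-2-yl)phenyl]chromen-4-one F1. Mono-O-ethylation of commercial 2-bromoresorcinol (EtI, K2CO3, acetone) would give 2-bromo-3-ethoxyphenol F2. Suzuki–Miyaura coupling of the two (Pd(OAc)2, SPhos, K3PO4, toluene/water, 90 °C), a ligand system suited to biaryls with three ortho substituents, comes back to the route at 16.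

Step 7. The acylation could spread over the two activated positions of the resorcinol-type ring (ortho versus para to the free OH). The electron-rich arylacetic acid could condense with itself. Reaction at the hindered phenol could also be slow.

The fallback delivers a small acyl group from the phenol oxygen and attaches the C3 aryl group by cross-coupling instead. It sets out from 16.
- Acetylation (Ac2O, pyridine) would give 3-ethoxy-2-[2-methoxy-5-(7-methoxy-4-oxochromen-3-yl)phenyl]phenyl acetate F3.
- Ortho-selective Fries rearrangement (TiCl4, 1,2-dichloroethane, 80 °C) would give 3-[3-(3-acetyl-6-ethoxy-2-hydroxyphenyl)-4-methoxyphenyl]-7-methoxychromen-4-one F4.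
- Condensation with Me2NCH(OMe)2 would give 3-[3-[3-[(E)-3-(dimethylamino)prop-2-enoyl]-6-ethoxy-2-hydroxyphenyl]-4-methoxyphenyl]-7-methoxychromen-4-one F5.
- Iodocyclisation (I2, CHCl3, rt) would give 7-ethoxy-3-iodo-8-[2-methoxy-5-(7-methoxy-4-oxochromen-3-yl)phenyl]chromen-4-one F6.
- Suzuki–Miyaura coupling with 4-methoxyphenylboronic acid (Pd(PPh3)4, Na2CO3, DME/water) comes back to the route at 20 and bypasses 18.

Step 10. Low solubility of the tetraphenol could limit the loading of the chiral phase. The enantiomers could be poorly discriminated, or slow interconversion on the column could blur the separation.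

The fallback is a covalent resolution. It sets out from 21. Exhaustive acylation with (1R,2S,5R)-(−)-menthyl chloroformate (Et3N, DMAP, CH2Cl2, 0 °C) would give two diastereomers, (M)-bisoflavolin C tetrakis[(1R,2S,5R)-menthyl carbonate] F7 and (P)-bisoflavolin C tetrakis[(1R,2S,5R)-menthyl carbonate] F8. These are separable by crystallisation or ordinary silica chromatography, in the way biaryl diols are resolved. Brief hydrolysis of the former (LiOH, THF/water, 0 °C, then mild acid) comes back to the route at 22.

Further compounds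
F1 | step 6 | 7-methoxy-3-[4-methoxy-3-(4,4,5,5-tetramethyl-1,3,2-dioxaborolan-2-yl)phenyl]chromen-4-one | COc1ccc(-c2coc3cc(OC)ccc3c2=O)cc1B1OC(C)(C)C(C)(C)O1
F2 | step 6 | 2-bromo-3-ethoxyphenol | CCOc1cccc(O)c1Br
F3 | step 7 | 3-ethoxy-2-[2-methoxy-5-(7-methoxy-4-oxochromen-3-yl)phenyl]phenyl acetate | CCOc1cccc(OC(C)=O)c1-c1cc(-c2coc3cc(OC)ccc3c2=O)ccc1OC
F4 | step 7 | 3-[3-(3-acetyl-6-ethoxy-2-hydroxyphenyl)-4-methoxyphenyl]-7-methoxychromen-4-one | CCOc1ccc(C(C)=O)c(O)c1-c1cc(-c2coc3cc(OC)ccc3c2=O)ccc1OC
F5 | step 7 | 3-[3-[3-[(E)-3-(dimethylamino)prop-2-enoyl]-6-ethoxy-2-hydroxyphenyl]-4-methoxyphenyl]-7-methoxychromen-4-one | CCOc1ccc(C(=O)/C=C/N(C)C)c(O)c1-c1cc(-c2coc3cc(OC)ccc3c2=O)ccc1OC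
F6 | step 7 | 7-ethoxy-3-iodo-8-[2-methoxy-5-(7-methoxy-4-oxochromen-3-yl)phenyl]chromen-4-one | CCOc1ccc2c(=O)c(I)coc2c1-c1cc(-c2coc3cc(OC)ccc3c2=O)ccc1OC
F7 | step 10 | (M)-bisoflavolin C tetrakis[(1R,2S,5R)-menthyl carbonate] | O=c1c(-c2ccc(OC(=O)O[C@@H]6C[C@H](C)CC[C@H]6C(C)C)c(-c3c(OC(=O)O[C@@H]7C[C@H](C)CC[C@H]7C(C)C)ccc4c(=O)c(-c5ccc(OC(=O)O[C@@H]8C[C@H](C)CC[C@H]8C(C)C)cc5)coc34)c2)coc2cc(OC(=O)O[C@@H]9C[C@H](C)CC[C@H]9C(C)C)ccc12
F8 | step 10 | (P)-bisoflavolin C tetrakis[(1R,2S,5R)-menthyl carbonate] | O=c1c(-c2ccc(OC(=O)O[C@@H]6C[C@H](C)CC[C@H]6C(C)C)c(-c3c(OC(=O)O[C@@H]7C[C@H](C)CC[C@H]7C(C)C)ccc4c(=O)c(-c5ccc(OC(=O)O[C@@H]8C[C@H](C)CC[C@H]8C(C)C)cc5)coc34)c2)coc2cc(OC(=O)O[C@@H]9C[C@H](C)CC[C@H]9C(C)C)ccc12
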